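The data were computed on assumed constants.

**Change the clock.** Plot these flasks against dose, the [G] charged times the time elapsed, and not against time. The rule of thumb is that if the steps need two molecules to meet, flasks of equal dose stand alike as shares of their charge.

| flask | G | remark | time |
|---|---|---|---|
| dusk | 2 mM | run made earlier |  |
| midnight | 26 mM | run made earlier |  |
| beta | 2.5 mM |  | 2.0 min |
| gamma | 5.0 mM |  | 2.0 min |
| alpha | 10 mM |  | 2.0 min |
| delta | 20 mM |  | 2.0 min |
| theta | 40 mM |  | 2.0 min |

| run | time / s | J / % |
|---|---|---|
| dusk | 10.0 | 0.3 |
| dusk | 15.0 | 0.2 |
| dusk | 30.0 | 0.6 |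
| dusk | 50.0 | 1.8 |
| dusk | 60.0 | 3.8 |
| dusk | 80.0 | 6.6 |
| midnight | 15.0 | 9.6 |
| midnight | 30.0 | 25.3 |
| midnight | 40.0 | 25.4 |
| midnight | 60.0 | 25.5 |
| midnight | 80.0 | 26.0 |

(each reading ± 0.3 percentage points)

- amount of J at the end, in percent of the G charged for beta, gamma, alpha, delta, theta, in this order
- the shape of the row from first to last (rises, then falls / hardly changes / falls all the way / rises all the way / falls, then rises)

- "hardly changes" means that all values lie within two and a half points (for a concentration: within two and a half percent of the largest)

**Read the stop.** The midnight flask holds 25.3% J at 30.0 s and 26.0% at 80.0 s, so it has stopped by the first of these times, near a quarter of its charge. Its dose at that reading, 0.780 M·s, is the stop dose, my estimate of the dose by which a flask has ceased to make J; take it as an upper mark, since the midnight flask was still climbing at 15.0 s and the stop lies somewhere between the two readings. Divide it by the asked time and the border charge is 6.50 mM. Alpha, delta and theta are charged above it, so read about a quarter for each, a share and not a fixed [J].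

**Find the border.** Test the rule on the dusk flask. It holds 6.6% at a dose of 0.160 M·s, while midnight holds 9.6% at 0.390 M·s, so dusk has more J per dose, and both flasks are still speeding up at these readings, so the rule breaks at dusk's charge. Expect the share to sink slowly as the charge grows. Gamma ends at 76.9% of the stop dose and beta at 38.5%, so both lie under the border. Dusk's lead per dose says to put gamma above midnight's share; beta, with the smaller dose, goes below gamma, still climbing. My row therefore rises, then falls.

**The check.** The forecast gave 18%, 45%, 64%, 33% and 16.5%, rises, then falls, from “exhaustion of something limited”. The flasks give 24.4%, 32.8%, 29.8%, 26.7% and 23.9%, rises, then falls.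

    G → J (k = 8.50 × 10⁻⁵ s⁻¹)
    2 G → D (k = 3.90 L mol⁻¹ s⁻¹)
    G + J → 2 J (k = 41.0 L mol⁻¹ s⁻¹)

**Why so little.** The step in which two G give D is the main reason for the low share: theta holds 23.9% J with it and 100% without it. Use the stop dose on delta: it puts the stop at 0.650 min, and delta's G has fallen under 2% of its charge by 0.530 min. Use it on beta, whose end dose lies short of the stop dose: after 2.00 min, beta still holds 13.3% G.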